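Readings and results were computed on assumed constants, noise included.

If every electrophile that reacts takes one nucleophile, the reacted part cannot pass c(nucleophile)/c(electrophile), here 120%. This ceiling names the limiting reagent on paper, and since it stands above the whole charge, that reagent is the electrophile.

all flasks: electrophile 10 mM
- winter: nucleophile 12 mM; free base 13 mM; run made earlier
- spring: nucleophile 12 mM; free base 12 mM; run made earlier
- autumn: nucleophile 12 mM; free base 17 mM; run made earlier
- red: nucleophile 12.0 mM; free base 16.0 mM; time 2.0 min
- blue: nucleophile 12.0 mM; free base 11.0 mM; time 2.0 min

- winter (time / s: electrophile / %, target / %): 10.0: 75.4, 21.5; 20.0: 65.0, 27.4; 50.0: 50.0, 31.5; 120: 34.3, 36.1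
- spring (time / s: electrophile / %, target / %): 30.0: 58.9, 29.3; 60.0: 47.1, 32.3; 90.0: 39.9, 33.9; 120: 34.7, 36.4
- autumn (time / s: electrophile / %, target / %): 15.0: 68.9, 25.8; 40.0: 53.5, 30.9; 80.0: 40.9, 34.4; 120: 32.6, 37.4

(standard deviation of a reading: 0.3 percentage points)



- part of the electrophile that has reacted at the end, red
- part of the electrophile that has reacted at the end, blue
- what raising the concentration of free base from its lowest to its highest value here does to the part of the electrophile that has reacted (changes below 5 percentage points count as none) (it rises / it falls / no change)

The settings can be taken one after the other. Nucleophile and electrophile were not varied in the earlier runs, and red and blue keep the same charges, so the ceiling stays at 120% and gives no difference between them. By hand, more time means more reaction, and the spring run is still losing electrophile, from 39.9% at 90.0 s to 34.7% at 120 s. But the asked 2.0 min is the time of that last reading. By hand, more free base should help too, yet from the spring run at 12 mM to the autumn run at 17 mM the reacted part goes from 65.3% to 67.4%, a step of 2.1 percentage points, less than the 5 points that counts. The cheapest estimate of my own therefore reads the reacted part straight off the runs at the same clock time: red lies between those two readings, blue at 11.0 mM lies just below the tested range, and the trend is no change.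

The forecast gives 67% for red, 64.7% for blue and no change; its ground: “Base therefore has only a weak effect”.

The flasks give 66.7% for red and 64.8% for blue, a change of 1.9 points, so no change.

    nucleophile ⇌ dormant form (K = 1.10, k = 0.0420 s⁻¹)
    acid set free → by-product carried off (k = 0.0570 s⁻¹)
    electrophile + nucleophile → acid set free + target (k = 3.70 M⁻¹ s⁻¹)
    target ⇌ isomer of the product (K = 0.890, k = 0.0250 s⁻¹)
    acid set free + free base ⇌ salt of the base, settled at all times (K = 9600 M⁻¹)
    nucleophile + acid set free ⇌ protonated nucleophile, settled at all times (K = 56000 M⁻¹)

Red ends below its ceiling of 120%, with 33% of its electrophile still there. A neighbouring flask, red with 40 mM of electrophile, has its ceiling brought down to 30.0%, which makes the nucleophile the limiting reagent on paper. That flask reaches 26.9% at 2.00 min, under the new ceiling, with 73.1% of its electrophile left and its free nucleophile down to 0.968% of the charge.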